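**Retrosynthetic overview**

- The target comes from 4'-O-benzylquercetin by sulfation of the 3-, 3'- and 7-hydroxyls (the chelated 5-OH stays free), then O-debenzylation and release of the acid form.
- The strategy rests on ring C: the enol carbon C3 (bearing the 3-O-sulfate oxygen) and the carbonyl carbon C4 are adjacent oxygenated carbons. The flavonol is therefore the stable enol of a flavan-3,4-dione, and C3–C4 is a pinacol bond between two aldehyde carbons.
- Key disconnection: the flavan-3,4-diol is opened at C3–C4 to a dialdehyde, the ether of a ring A salicylaldehyde with an α-aryl glycolaldehyde. Ring C is the only ring formed; rings A and B are bought.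
- The dialdehyde comes from a Mitsunobu ether (O1–C2 bond) of a ring A phenol aldehyde with a ring B mandelate by reduction and re-oxidation. The mandelate comes from the ring B aldehyde by Jocic–Reeve homologation.

Key step: step 8

Assumption: the target is drawn as the free tris(hydrogen sulfate), so the sulfate esters are carried as triethylammonium salts and the acid form is released only in the last operation on a cold acidic resin; compounds 5 to 13 are racemic and one enantiomer is drawn.

**Route**

Step 1
Reactants: 1 2,4,6-trihydroxybenzaldehyde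
Product: 2 2-hydroxy-4,6-bis(methoxymethoxy)benzaldehyde
Conditions: MOMCl (2.1 equiv), iPr2NEt, CH2Cl2, 0 °C → rt
Reagents that add atoms: chloromethyl methyl ether, COCCl
Why: Base-mediated O-alkylation of phenols (MOM ether formation), in which the para and one of the two equivalent ortho hydroxyls react while the remaining ortho hydroxyl, hydrogen-bonded to the formyl group, should stay free as the later O1.

Step 2
Reactants: 3 4-(benzyloxy)-3-hydroxybenzaldehyde
Product: 4 4-(benzyloxy)-3-(methoxymethoxy)benzaldehyde
Conditions: MOMCl, iPr2NEt, CH2Cl2, 0 °C → rt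
Reagents that add atoms: chloromethyl methyl ether, COCCl
Why: Standard MOM ether formation on the only free phenol, giving a 3'-oxygen that can later be unmasked by acid while the 4'-benzyl ether stays.

Step 3
Reactants: 4 4-(benzyloxy)-3-(methoxymethoxy)benzaldehyde
Product: 6 rac-2-[4-(benzyloxy)-3-(methoxymethoxy)phenyl]-2-hydroxyacetic acid, via tribromomethyl carbinol 5 (not isolated)
Conditions: CHBr3, KOH, LiCl, 1,4-dioxane–H2O, 0–5 °C; then cold 1 M HCl to pH 3
Reagents that add atoms: bromoform, BrC(Br)Br; potassium hydroxide, [K+].[OH-]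
Why: Jocic–Reeve reaction, in which the tribromomethyl anion adds to the aldehyde, the carbinol closes to a gem-dibromo epoxide, hydroxide opens it at the benzylic carbon and the acyl bromide is hydrolysed, giving the racemic mandelic acid under basic conditions that spare the MOM and benzyl ethers.

Step 4
Reactants: 6 rac-2-[4-(benzyloxy)-3-(methoxymethoxy)phenyl]-2-hydroxyacetic acid
Product: 7 methyl rac-2-[4-(benzyloxy)-3-(methoxymethoxy)phenyl]-2-hydroxyacetate
Conditions: MeI, KHCO3, DMF, rt
Reagents that add atoms: iodomethane, CI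
Why: Carboxylate O-alkylation (SN2) under weakly basic conditions that leave the secondary hydroxyl and the acid-labile MOM ether untouched.

Step 5
Reactants: 2 2-hydroxy-4,6-bis(methoxymethoxy)benzaldehyde; 7 methyl rac-2-[4-(benzyloxy)-3-(methoxymethoxy)phenyl]-2-hydroxyacetate
Product: 8 methyl rac-2-[4-(benzyloxy)-3-(methoxymethoxy)phenyl]-2-[2-formyl-3,5-bis(methoxymethoxy)phenoxy]acetate
Conditions: PPh3, DIAD, THF, 0 °C → rt
Reagents that add atoms: none
Why: Mitsunobu etherification of an acidic ortho-formyl phenol with a mandelate, which has no β-hydrogen to eliminate, forming the O1–C2 bond with inversion at a centre that is racemic anyway.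

Step 6
Reactants: 8 methyl rac-2-[4-(benzyloxy)-3-(methoxymethoxy)phenyl]-2-[2-formyl-3,5-bis(methoxymethoxy)phenoxy]acetate
Product: 9 rac-2-[4-(benzyloxy)-3-(methoxymethoxy)phenyl]-2-[2-(hydroxymethyl)-3,5-bis(methoxymethoxy)phenoxy]ethanol
Conditions: LiAlH4, THF, 0 °C; H2O/NaOH work-up
Reagents that add atoms: none
Why: Hydride reduction of the ester and the aryl aldehyde in one operation brings both carbons to the alcohol level, so that they can be raised together to the aldehyde level without a chemoselective partial reduction.

Step 7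
Reactants: 9 rac-2-[4-(benzyloxy)-3-(methoxymethoxy)phenyl]-2-[2-(hydroxymethyl)-3,5-bis(methoxymethoxy)phenoxy]ethanol
Product: 10 rac-2-{1-[4-(benzyloxy)-3-(methoxymethoxy)phenyl]-2-oxoethoxy}-4,6-bis(methoxymethoxy)benzaldehyde
Conditions: Dess–Martin periodinane (2.5 equiv), NaHCO3, CH2Cl2, 0 °C → rt; filtered through neutral silica and used at once
Reagents that add atoms: none
Why: Dess–Martin oxidation of both primary alcohols under buffered, non-basic conditions, chosen because the α-aryl-α-aryloxy aldehyde enolises easily and would not tolerate the amine base of an activated-DMSO oxidation.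

Step 8
Reactants: 10 rac-2-{1-[4-(benzyloxy)-3-(methoxymethoxy)phenyl]-2-oxoethoxy}-4,6-bis(methoxymethoxy)benzaldehyde
Product: 11 rac-(2R,3S,4S)-4'-(benzyloxy)-3',5,7-tris(methoxymethoxy)flavan-3,4-diol (2,3-trans-3,4-cis)
Conditions: SmI2 (3 equiv, 0.1 M in THF), t-BuOH (2 equiv), THF, −78 → 0 °C, slow addition of 10 to a final 0.005 M; aq. NaHCO3/Na2S2O3 work-up
Reagents that add atoms: none
Why: Inner-sphere electron transfer from SmI2 to the aryl aldehyde, which is conjugated and held to the metal by its flanking ortho oxygens, should give a trivalent-samarium ketyl at C4 that attacks the carbon of the samarium-bound aliphatic aldehyde, after which a second electron and protonation complete the diol; the closest known reaction type is the SmI2 intramolecular pinacol coupling of 1,6-dialdehydes to cyclic cis-1,2-diols. Ring C closes by 6-exo-trig attack of the C4 ketyl carbon on the C3 carbonyl, which forms the C3–C4 bond. The two new stereocentres are expected cis because both oxygens stay bound to one trivalent samarium in the cyclic transition state, and the C3 oxygen is expected trans to the pseudo-equatorial 2-aryl group on the existing racemic C2 centre. The step needs ring closure over intermolecular coupling, which slow addition at high dilution and the chelate should secure. It also needs C–C coupling over expulsion of the ring A aryloxide from a doubly reduced aliphatic aldehyde, which is favoured by preferential reduction of the aryl aldehyde, low temperature and the absence of HMPA. The reagent is essentially neutral, so the enolisable aldehyde is not drawn into aldol closure to a dihydrobenzofuran, and since all three stereocentres are erased in step 9 the diastereoselectivity is not critical.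

Step 9
Reactants: 11 rac-(2R,3S,4S)-4'-(benzyloxy)-3',5,7-tris(methoxymethoxy)flavan-3,4-diol
Product: 14 4'-(benzyloxy)-3-hydroxy-3',5,7-tris(methoxymethoxy)flavone, via dihydroflavonol ketol 12 (not isolated), via flavan-3,4-dione 13 (not isolated)
Conditions: IBX (3 equiv), DMSO, rt → 40 °C; aq. NaHCO3 work-up
Reagents that add atoms: none
Why: IBX oxidation of a vicinal diol to the 1,2-dione without glycol cleavage and without an ionising leaving group at the electron-rich benzylic C4, after which the 2-aryl-3,4-dione should tautomerise through its acidic C2–H to the aromatic 3-hydroxychromen-4-one, removing all stereocentres.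

Step 10
Reactants: 14 4'-(benzyloxy)-3-hydroxy-3',5,7-tris(methoxymethoxy)flavone
Product: 15 4'-(benzyloxy)-3,3',5,7-tetrahydroxyflavone (4'-O-benzylquercetin)
Conditions: 3 M aq. HCl, MeOH–THF, 50 °C
Reagents that add atoms: none
Why: Acid-catalysed acetal cleavage (transacetalisation to methanol) removes the three MOM ethers, while the benzyl aryl ether and the flavonol core are stable to these conditions.

Step 11
Reactants: 15 4'-(benzyloxy)-3,3',5,7-tetrahydroxyflavone
Product: 16 tris(triethylammonium) 4'-(benzyloxy)-5-hydroxyflavone-3,3',7-triyl tris(sulfate)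
Conditions: SO3·NEt3 (6 equiv), DMA, 65 °C; precipitation with Et2O, Sephadex LH-20
Reagents that add atoms: sulfur trioxide–triethylamine complex, CC[N+](CC)(CC)S(=O)(=O)[O-]
Why: O-Sulfation of phenolic and enolic hydroxyls with an amine–sulfur trioxide complex, in which the 5-OH, strongly hydrogen-bonded to the C4 carbonyl, is the least reactive hydroxyl of a flavonoid and should stay free, while the 4'-oxygen is blocked as its benzyl ether.

Step 12
Reactants: 16 tris(triethylammonium) 4'-(benzyloxy)-5-hydroxyflavone-3,3',7-triyl tris(sulfate)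
Product: 18 quercetin 3,3',7-tris(hydrogen sulfate), via debenzylated triethylammonium salt 17 (not isolated)
Conditions: H2 (1 atm), 10% Pd/C, MeOH–H2O, rt; filtration; then Dowex 50W-X8 (H+ form), H2O, 0–5 °C, freeze-drying
Reagents that add atoms: none
Why: Catalytic hydrogenolysis of the benzyl aryl ether, to which aryl sulfate salts and the flavone C2=C3 bond are inert under these mild conditions, followed by cation exchange that replaces triethylammonium by protons in the cold to limit hydrolysis of the sulfate esters.

**Compound list**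

1 | 2,4,6-trihydroxybenzaldehyde | O=Cc1c(O)cc(O)cc1O | starting material
2 | 2-hydroxy-4,6-bis(methoxymethoxy)benzaldehyde | O=Cc1c(O)cc(OCOC)cc1OCOC | intermediate
3 | 4-(benzyloxy)-3-hydroxybenzaldehyde | O=Cc1ccc(OCc2ccccc2)c(O)c1 | starting material
4 | 4-(benzyloxy)-3-(methoxymethoxy)benzaldehyde | O=Cc1ccc(OCc2ccccc2)c(OCOC)c1 | intermediate
5 | rac-1-[4-(benzyloxy)-3-(methoxymethoxy)phenyl]-2,2,2-tribromoethanol (not isolated) | O[C@@H](C(Br)(Br)Br)c1ccc(OCc2ccccc2)c(OCOC)c1 | intermediate
6 | rac-2-[4-(benzyloxy)-3-(methoxymethoxy)phenyl]-2-hydroxyacetic acid | O[C@H](C(=O)O)c1ccc(OCc2ccccc2)c(OCOC)c1 | intermediate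
7 | methyl rac-2-[4-(benzyloxy)-3-(methoxymethoxy)phenyl]-2-hydroxyacetate | O[C@H](C(=O)OC)c1ccc(OCc2ccccc2)c(OCOC)c1 | intermediate
8 | methyl rac-2-[4-(benzyloxy)-3-(methoxymethoxy)phenyl]-2-[2-formyl-3,5-bis(methoxymethoxy)phenoxy]acetate | O=Cc1c(OCOC)cc(OCOC)cc1O[C@@H](C(=O)OC)c1ccc(OCc2ccccc2)c(OCOC)c1 | intermediate
9 | rac-2-[4-(benzyloxy)-3-(methoxymethoxy)phenyl]-2-[2-(hydroxymethyl)-3,5-bis(methoxymethoxy)phenoxy]ethanol | OCc1c(OCOC)cc(OCOC)cc1O[C@@H](CO)c1ccc(OCc2ccccc2)c(OCOC)c1 | intermediate
10 | rac-2-{1-[4-(benzyloxy)-3-(methoxymethoxy)phenyl]-2-oxoethoxy}-4,6-bis(methoxymethoxy)benzaldehyde | O=Cc1c(OCOC)cc(OCOC)cc1O[C@@H](C=O)c1ccc(OCc2ccccc2)c(OCOC)c1 | intermediate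
11 | rac-(2R,3S,4S)-4'-(benzyloxy)-3',5,7-tris(methoxymethoxy)flavan-3,4-diol (2,3-trans-3,4-cis) | O[C@@H]1[C@H](O)[C@@H](c2ccc(OCc3ccccc3)c(OCOC)c2)Oc2cc(OCOC)cc(OCOC)c21 | intermediate
12 | rac-(2R,3R)-4'-(benzyloxy)-3-hydroxy-3',5,7-tris(methoxymethoxy)flavan-4-one (not isolated) | O=C1[C@H](O)[C@@H](c2ccc(OCc3ccccc3)c(OCOC)c2)Oc2cc(OCOC)cc(OCOC)c21 | intermediate
13 | rac-4'-(benzyloxy)-3',5,7-tris(methoxymethoxy)flavan-3,4-dione (not isolated) | O=C1C(=O)[C@@H](c2ccc(OCc3ccccc3)c(OCOC)c2)Oc2cc(OCOC)cc(OCOC)c21 | intermediate
14 | 4'-(benzyloxy)-3-hydroxy-3',5,7-tris(methoxymethoxy)flavone | O=c1c(O)c(-c2ccc(OCc3ccccc3)c(OCOC)c2)oc2cc(OCOC)cc(OCOC)c12 | intermediate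
15 | 4'-(benzyloxy)-3,3',5,7-tetrahydroxyflavone (4'-O-benzylquercetin) | O=c1c(O)c(-c2ccc(OCc3ccccc3)c(O)c2)oc2cc(O)cc(O)c12 | intermediate
16 | tris(triethylammonium) 4'-(benzyloxy)-5-hydroxyflavone-3,3',7-triyl tris(sulfate) | O=c1c(OS(=O)(=O)[O-])c(-c2ccc(OCc3ccccc3)c(OS(=O)(=O)[O-])c2)oc2cc(OS(=O)(=O)[O-])cc(O)c12.CC[NH+](CC)CC.CC[NH+](CC)CC.CC[NH+](CC)CC | intermediate
17 | tris(triethylammonium) quercetin 3,3',7-tris(sulfate) (not isolated) | O=c1c(OS(=O)(=O)[O-])c(-c2ccc(O)c(OS(=O)(=O)[O-])c2)oc2cc(OS(=O)(=O)[O-])cc(O)c12.CC[NH+](CC)CC.CC[NH+](CC)CC.CC[NH+](CC)CC | intermediate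
18 | quercetin 3,3',7-tris(hydrogen sulfate) | O=c1c(OS(=O)(=O)O)c(-c2ccc(O)c(OS(=O)(=O)O)c2)oc2cc(OS(=O)(=O)O)cc(O)c12 | target

**Step count**

Total: 12 steps. Longest linear sequence: 11 steps (3 → 18 through steps 2 to 12).

**Steps most likely to fail**

Step 8 (samarium pinacol closure). The aliphatic aldehyde may be reduced before it is trapped and then lose the ring A aryloxide from the neighbouring carbon. Intermolecular coupling or plain reduction back to diol 9 may also win over ring closure. The fallback forms the same C3–C4 link as an alkene and oxygenates it afterwards. It sets out from dialdehyde 10, which is methylenated at both formyl groups by a Wittig reaction (Ph3PCH3Br, KN(SiMe3)2, THF, −78 → 0 °C) to 1-ethenyl-2-({1-[4-(benzyloxy)-3-(methoxymethoxy)phenyl]prop-2-en-1-yl}oxy)-4,6-bis(methoxymethoxy)benzene F1. Ring-closing metathesis with second-generation Grubbs catalyst (CH2Cl2, 40 °C) then gives rac-4'-(benzyloxy)-3',5,7-tris(methoxymethoxy)flav-3-ene F2. Dihydroxylation with catalytic OsO4 and NMO (acetone–H2O) should add both oxygens to the face opposite the 2-aryl group, and the route is rejoined at diol 11.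

Step 9 (double oxidation and enolisation). Glycol C–C cleavage, ionisation at the doubly activated benzylic C4, or stalling at the ketol stage may compete with clean passage to the dione. The fallback stages the oxidation with two mechanistically different oxidants. It sets out from diol 11, whose electron-rich benzylic C4 carbinol alone is dehydrogenated by hydride abstraction with DDQ (1,4-dioxane, rt) to ketol 12, which is isolated in this variant. The remaining secondary alcohol, now next to a ketone and no longer prone to ionise, is oxidised by the Parikh–Doering method (SO3·pyridine, DMSO, Et3N, 0 °C → rt) to dione 13, which should enolise in the basic medium. The route is rejoined at flavonol 14.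

Step 11 (threefold sulfation). Sulfation may stop short at the hindered 3- and 3'-oxygens or reach the chelated 5-OH, and mixtures of charged partial sulfates are hard to separate. The fallback installs the sulfates as neutral, chromatographable diesters. It sets out from 15, which is treated with 2,2,2-trichloroethyl chlorosulfate (3.3 equiv), Et3N and DMAP in THF to give 4'-(benzyloxy)-5-hydroxyflavone-3,3',7-triyl tris(2,2,2-trichloroethyl sulfate) F3, purified on silica. Pd/C with HCO2NH4 under H2 in MeOH should then remove the three trichloroethyl groups and the benzyl ether together to give triammonium quercetin 3,3',7-tris(sulfate) F4. Cation exchange as in step 12 rejoins the route at target 18.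

**Further compounds**

F1 | step 8 | rac-1-ethenyl-2-({1-[4-(benzyloxy)-3-(methoxymethoxy)phenyl]prop-2-en-1-yl}oxy)-4,6-bis(methoxymethoxy)benzene | C=Cc1c(OCOC)cc(OCOC)cc1O[C@@H](C=C)c1ccc(OCc2ccccc2)c(OCOC)c1
F2 | step 8 | rac-4'-(benzyloxy)-3',5,7-tris(methoxymethoxy)flav-3-ene | C1=C[C@@H](c2ccc(OCc3ccccc3)c(OCOC)c2)Oc2cc(OCOC)cc(OCOC)c21
F0 | step 9 | none | none
F3 | step 11 | 4'-(benzyloxy)-5-hydroxyflavone-3,3',7-triyl tris(2,2,2-trichloroethyl sulfate) | O=c1c(OS(=O)(=O)OCC(Cl)(Cl)Cl)c(-c2ccc(OCc3ccccc3)c(OS(=O)(=O)OCC(Cl)(Cl)Cl)c2)oc2cc(OS(=O)(=O)OCC(Cl)(Cl)Cl)cc(O)c12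
F4 | step 11 | triammonium quercetin 3,3',7-tris(sulfate) | O=c1c(OS(=O)(=O)[O-])c(-c2ccc(O)c(OS(=O)(=O)[O-])c2)oc2cc(OS(=O)(=O)[O-])cc(O)c12.[NH4+].[NH4+].[NH4+]
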